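(The runs are calculated for substances that don't exist; scatter was added.)

Ochre, the flask in question, was due its next 40 min, and I had to choose how to spend them from its readings and those of blue.

the same everywhere: substrate 38 mM; second reagent 41.8 mM; gas 1.7 mM (held)
- ochre: temperature 25 °C; the very flask that is asked about, followed so far
- blue: temperature 31 °C; run made earlier
- flask: temperature 25 °C; time 40 min

- ochre (time / min: target / %, substrate / %): 4.00: 16.1, 15.8; 12.0: 26.3, 0.1; 20.0: 27.2, 1.5; 30.0: 29.4, 2.3
- blue (time / min: target / %, substrate / %): 4.00: 18.8, 6.1; 12.0: 24.7, 1.4; 20.0: 26.4, 3.3; 30.0: 29.9, 2.3

(scatter of a reading: 1 percentage point)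

1. target, in percent of the substrate first charged, at 40 min
2. what to do for the largest gain in target; "none" if nothing gains more than 2 percentage points (noon / autumn / midnight / dusk / none)
3. target present, with what was taken out counted in, in percent of the substrate first charged, after noon
4. target present, with what was taken out counted in, in percent of the substrate first charged, after dusk

- noon: at 40 min take out 90 % of the target then present, then wait 40 min
- autumn: at 40 min raise the temperature by 25 K, then wait 40 min
- midnight: change nothing and wait 40 min more
- dusk: at 40 min add second reagent, 100 % of the amount charged, then wait 40 min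

- target that was removed still counts
- at the start none of the gas is in solution
- additions bring no volume worth counting

By 12.0 min the ochre substrate read 0.1 % and the target 26.3 %, so 73.6 % of the charge stood in neither. After that, target crept upward. I called that unseen share the store and took it as draining pseudo-first-order, with a drain constant k, the fraction of the store reaching target per minute. Integrating that one rate gave the reckoning:

store at the last ochre reading = 1 − target − substrate = 68.3 %

k = rise of target per minute ÷ store = 0.00252 min⁻¹

target gained in a wait = store × (1 − exp(−k × wait))

This put ochre at 31.1 % at 40 min, with a drain half-life of 275 min, longer than the wait. Midnight therefore offered 6.4 percentage points. I reckoned noon the same, since no reading showed target falling. Dusk I could not reckon, as both runs charged 41.8 mM.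

Blue's k came out 1.69 times ochre's for a step from 25 °C to 31 °C. Compounding that ratio over 4 such steps, slightly fewer than 25 K holds, gave autumn 37 points. The ratio is coarse, since ochre's target rose 3.1 points against a scatter of 1 point, but autumn stood 31 points above midnight. I chose autumn.

The forecast gave 31 %, autumn, 37 % after noon and 39 % after dusk, reading that “most material sits in a reversible reservoir that slowly feeds target”.

The flask gave 32.6 % at 40 min and the best option autumn, with gains of 27 points for autumn, 6.7 points for midnight, 6.7 points for noon and 5.6 points for dusk. With what was taken out counted in, target stood at 39.3 % after noon, and after dusk it stood at 38.2 %.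

    substrate + partner → intermediate (k = 1.18 M⁻¹ s⁻¹, Ea = 39.0 kJ mol⁻¹)
    second reagent + intermediate → target (k = 0.348 M⁻¹ s⁻¹, Ea = 43.0 kJ mol⁻¹)
    substrate + second reagent → side product (k = 0.0414 M⁻¹ s⁻¹, Ea = 47.0 kJ mol⁻¹)
    gas ⇌ partner, rate k4*(csat - [partner]) (kL = 4.29 s⁻¹)
    substrate ⇌ dormant form (K = 17.0, k = 0.00429 s⁻¹, Ea = 83.0 kJ mol⁻¹, ΔH = −19.0 kJ mol⁻¹)
    (constants at 25 °C)

The flask had not come to rest at 40 min. Carried to 400 min, k gave target 71.9 %, and the flask gives 62.9 %, which is 9 points lower. My store had counted side product as well, 22.2 % at 40.0 min and 30.5 % at 400 min. Over the same stretch the dormant form fell from 43.2 % to 6.17 %. Second reagent, in its own charge, went from 50.2 % to 15.1 %, and at 400 min the flask still held that 6.17 % of dormant form.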